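The target is robinetinidol-(4α→6)-epigallocatechin, with upper unit rings A, C, B and lower unit rings D, F, E. Retrosynthesis: remove nine O-benzyl groups; take the ring-F carbinol C3 back to a ketone and then to its C3=C4 ethyl enol ether; cut ring F at C4–C4a and O1–C2 in one stroke; last, cut the interflavan bond C4 (ring C)–C6 (ring D).
Forward: rings A/C/B come ready-made from (+)-dihydrorobinetin and become a C4 electrophile. Phloroglucinol is attached as ring D, its two hydroxyls next to the new bond are benzylated, and the para one is left free. Rings F and E are then added in one step with a 2-ethoxycinnamaldehyde, and hydrolysis, reduction and hydrogenolysis finish the route.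
Enabling feature: in ring D the unit H–O1–C8a=C4a–H is the enol of a phloroglucinol, a 1,3-C,O-bisnucleophile. C4–C3(O)–C2(aryl) of ring F is a 2-oxygenated enal in disguise (C4 = carbonyl carbon, C2 = β-carbon). Condensation gives the ortho-quinone methide O1=C8a–C4a=C4–C3=C2, a 1-oxatriene that closes to ring F by oxa-6π electrocyclisation.
The only free O–H of ring D lies para to the flavanyl-bearing carbon, so this closure can give only the 4→6 isomer, the connectivity that direct flavanol coupling disfavours. The ethoxy group stores the C3 oxygen and keeps C2 epimerisable.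
Stereochemistry: C2 and C3 of ring C come from the chiral pool; C4 of ring C is set by anchimeric assistance of the 3-acetate (attack trans to C3–O); C2 and C3 of ring F are set together, as the cis pair, by a stereoconvergent Noyori hydrogenation (dynamic kinetic resolution) of the C2-labile flavan-3-one.

Key step: step 11

Assumption: natural (+)-(2R,3R)-dihydrorobinetin and 3,4,5-tris(benzyloxy)benzaldehyde are taken as catalogue compounds.

Step 1
Reactants: 1 3,4,5-tris(benzyloxy)benzaldehyde; 2 ethyl 2-ethoxyacetate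
Product: 3 ethyl (Z)-2-ethoxy-3-[3,4,5-tris(benzyloxy)phenyl]prop-2-enoate
Conditions: KOtBu, THF, −10 °C to rt (2 in excess)
Reagents that add atoms: none
Why: A Claisen-type ester aldol condensation (addition of the α-ethoxy ester enolate to the non-enolisable aldehyde, then E1cB loss of hydroxide) should give the α-ethoxycinnamate, mainly the Z isomer with aryl trans to the ester, and the alkene geometry has no bearing on later steps.

Step 2
Reactants: 3 ethyl (Z)-2-ethoxy-3-[3,4,5-tris(benzyloxy)phenyl]prop-2-enoate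
Product: 4 (Z)-2-ethoxy-3-[3,4,5-tris(benzyloxy)phenyl]prop-2-en-1-ol
Conditions: iBu2AlH (DIBAL-H), CH2Cl2, −78 °C
Reagents that add atoms: none
Why: Hydride reduction of a conjugated ester with iBu2AlH goes 1,2 to the allylic alcohol and leaves the enol ether, the alkene and the benzyl ethers untouched.

Step 3
Reactants: 4 (Z)-2-ethoxy-3-[3,4,5-tris(benzyloxy)phenyl]prop-2-en-1-ol
Product: 5 (Z)-2-ethoxy-3-[3,4,5-tris(benzyloxy)phenyl]prop-2-enal
Conditions: MnO2, CH2Cl2, rt
Reagents that add atoms: none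
Why: The heterogeneous MnO2 oxidation is selective for allylic alcohols, stops at the aldehyde and is neutral, which the acid-sensitive enol ether requires.

Step 4
Reactants: 6 (+)-dihydrorobinetin, (2R,3R)-3,7-dihydroxy-2-(3,4,5-trihydroxyphenyl)chroman-4-one
Product: 7 (2R,3R)-7-(benzyloxy)-3-hydroxy-2-[3,4,5-tris(benzyloxy)phenyl]chroman-4-one
Conditions: BnBr, K2CO3, DMF, rt, N2
Reagents that add atoms: benzyl bromide BrCc1ccccc1
Why: In this Williamson ether synthesis K2CO3 deprotonates only the four phenols, so the secondary 3-OH stays free and the 2,3-trans pair (the more stable arrangement) is not disturbed.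

Step 5
Reactants: 7 (2R,3R)-7-(benzyloxy)-3-hydroxy-2-[3,4,5-tris(benzyloxy)phenyl]chroman-4-one
Product: 8 (2R,3S,4R)-7-(benzyloxy)-2-[3,4,5-tris(benzyloxy)phenyl]chromane-3,4-diol (2,3-trans-3,4-trans)
Conditions: NaBH4, THF–EtOH, 0 °C
Reagents that add atoms: none
Why: Borohydride reduction of the flavanonol carbonyl with axial hydride delivery should give mainly the equatorial 4α-alcohol, and since C4 is ionised in step 7 its configuration here is of no consequence.

Step 6
Reactants: 8 (2R,3S,4R)-7-(benzyloxy)-2-[3,4,5-tris(benzyloxy)phenyl]chromane-3,4-diol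
Product: 9 3,4-di-O-acetate of 8 (all three centres spatially unchanged)
Conditions: Ac2O, pyridine, DMAP (cat.), CH2Cl2, rt
Reagents that add atoms: acetic anhydride CC(=O)OC(C)=O
Why: DMAP-catalysed acylation puts a leaving group on the benzylic C4 oxygen and a participating ester on the C3 oxygen.

Step 7
Reactants: 9 3,4-di-O-acetate of 8; 10 phloroglucinol
Product: 11 (2R,3S,4S)-7-(benzyloxy)-2-[3,4,5-tris(benzyloxy)phenyl]-4-(2,4,6-trihydroxyphenyl)chroman-3-yl acetate (aryl 4α; 3,4-trans)
Conditions: 10 (5 equiv), BF3·OEt2 (cat.), 1,4-dioxane–CH2Cl2, 0 °C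
Reagents that add atoms: none
Why: In this Friedel–Crafts alkylation the Lewis acid ionises the 4-acetate to a para-alkoxybenzyl cation, the β-oriented 3-acetate shields the β-face by anchimeric assistance so that the arene attacks from the α-face and sets C4 trans to C3, and the three equivalent CH positions of 10 leave no regiochemical choice.

Step 8
Reactants: 11 (2R,3S,4S)-7-(benzyloxy)-2-[3,4,5-tris(benzyloxy)phenyl]-4-(2,4,6-trihydroxyphenyl)chroman-3-yl acetate
Product: 12 (2R,3S,4S)-7-(benzyloxy)-4-[2,6-dihydroxy-4-(triisopropylsilyloxy)phenyl]-2-[3,4,5-tris(benzyloxy)phenyl]chroman-3-yl acetate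
Conditions: iPr3SiCl (1.0 equiv), imidazole, DMF, 0 °C
Reagents that add atoms: chlorotriisopropylsilane CC(C)[Si](Cl)(C(C)C)C(C)C
Why: In this sterically controlled O-silylation two hydroxyls of ring D flank the bulky flavan-4-yl group, so the bulky chlorosilane should take the unhindered hydroxyl para to it.

Step 9
Reactants: 12 (2R,3S,4S)-7-(benzyloxy)-4-[2,6-dihydroxy-4-(triisopropylsilyloxy)phenyl]-2-[3,4,5-tris(benzyloxy)phenyl]chroman-3-yl acetate
Product: 13 (2R,3S,4S)-7-(benzyloxy)-4-[2,6-bis(benzyloxy)-4-(triisopropylsilyloxy)phenyl]-2-[3,4,5-tris(benzyloxy)phenyl]chroman-3-yl acetate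
Conditions: BnBr, K2CO3, DMF, rt to 40 °C
Reagents that add atoms: benzyl bromide BrCc1ccccc1
Why: A Williamson ether synthesis caps the two remaining phenols, while the acetate and the bulky aryl silyl ether tolerate anhydrous carbonate.

Step 10
Reactants: 13 (2R,3S,4S)-7-(benzyloxy)-4-[2,6-bis(benzyloxy)-4-(triisopropylsilyloxy)phenyl]-2-[3,4,5-tris(benzyloxy)phenyl]chroman-3-yl acetate
Product: 14 (2R,3S,4S)-7-(benzyloxy)-4-[2,6-bis(benzyloxy)-4-hydroxyphenyl]-2-[3,4,5-tris(benzyloxy)phenyl]chroman-3-ol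
Conditions: NaOH, EtOH–THF–H2O, 40 °C; then 1 M HCl
Reagents that add atoms: none
Why: Saponification of the acetate and hydroxide cleavage of the phenolic silyl ether (phenoxide is a good leaving group on silicon) free the 3-OH and the single phenol of ring D, and benzyl ethers are inert to base.

Step 11
Reactants: 14 (2R,3S,4S)-7-(benzyloxy)-4-[2,6-bis(benzyloxy)-4-hydroxyphenyl]-2-[3,4,5-tris(benzyloxy)phenyl]chroman-3-ol; 5 (Z)-2-ethoxy-3-[3,4,5-tris(benzyloxy)phenyl]prop-2-enal
Product: 17 (2R,3S,4S)-7-(benzyloxy)-4-{5,7-bis(benzyloxy)-3-ethoxy-2-[3,4,5-tris(benzyloxy)phenyl]-2H-chromen-6-yl}-2-[3,4,5-tris(benzyloxy)phenyl]chroman-3-ol (both epimers at C2 of ring F), via benzodioxaborin 15 (not isolated), via ortho-quinone methide 16 (not isolated)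
Conditions: PhB(OH)2 (2 equiv), EtCO2H (cat.), toluene, reflux, Dean–Stark trap
Reagents that add atoms: none
Why: PhB(OH)2 esterifies the only free phenol of 14 and binds the aldehyde of 5, so the C–C bond forms inside a six-membered boron chelate at the ring-D carbon ortho to that oxygen and gives 15 (bond C4–C4a); at reflux 15 loses PhBO in a retro-[4+2] to give the vinylogous ortho-quinone methide 16, which closes by a thermal disrotatory oxa-6π electrocyclisation (bond O1–C2), driven by rearomatisation of ring D. The closest known reaction type is the boronic-acid- or amine-salt-mediated formal [3+3] synthesis of 2H-chromenes from phenols and α,β-unsaturated aldehydes. Ring F is the only ring closed, and it closes pericyclically as a six-atom, six-electron electrocyclisation of a 1-oxatriene, not by an ionic exo or endo attack. The one new stereocentre, C2 of ring F, is not controlled here and need not be, since the C3 enol ether becomes a ketone in step 12, which makes C2 epimerisable, and step 13 then sets it. Three selectivities are needed: 1,2- rather than 1,4-attack on the enal, secured by the boron chelate and by the 2-ethoxy donor, which deactivates the β-carbon as a Michael acceptor; the site on ring D, secured because the two CH positions ortho to the free OH are equivalent and are the only open ones; and 4→6 rather than 4→8 connectivity, secured because the oxygens flanking the flavanyl carbon are benzyl ethers, so the sole O–H that can become the quinone methide carbonyl lies para to it.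

Step 12
Reactants: 17 3-ethoxy-2H-chromene dimer (both epimers at C2 of ring F)
Product: 18 (2R,3S,4S)-7-(benzyloxy)-4-{5,7-bis(benzyloxy)-3-oxo-2-[3,4,5-tris(benzyloxy)phenyl]chroman-6-yl}-2-[3,4,5-tris(benzyloxy)phenyl]chroman-3-ol (C2 of ring F epimeric and labile)
Conditions: 0.5 M HCl, THF, 0 °C to rt, argon
Reagents that add atoms: water O
Why: Acid hydrolysis of the enol ether (protonation at C4, addition of water at C3, loss of ethanol) should give the flavan-3-one and turns C4 into the CH2 of the target.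

Step 13
Reactants: 18 flavan-3-one dimer (C2 of ring F epimeric)
Product: 19 nona-O-benzyl-robinetinidol-(4α→6)-epigallocatechin (upper unit 2R,3S,4S; lower unit 2R,3R)
Conditions: H2 (20 atm), trans-RuCl2[(S)-BINAP][(R,R)-DPEN] (cat.), KOtBu (cat.), iPrOH–toluene, rt
Reagents that add atoms: none
Why: This is a Noyori asymmetric hydrogenation under dynamic kinetic resolution, the reaction type known for configurationally labile 2-substituted cyclohexanones: KOtBu epimerises C2 of ring F (a benzylic, α-oxy and α-keto C–H) faster than the ketone is reduced, and the chiral ruthenium hydride should reduce only the (2R)-epimer with hydride delivery to the C3 face anti to ring E, so C2 (R) and C3 (R) are set together as the 2,3-cis pair, the (S)-diphosphine being chosen by analogy with the sense known for 2-alkyl- and 2-alkoxycyclohexanones.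

Step 14
Reactants: 19 nona-O-benzyl-robinetinidol-(4α→6)-epigallocatechin
Product: 20 robinetinidol-(4α→6)-epigallocatechin (target)
Conditions: H2 (1 atm), Pd(OH)2/C, THF–MeOH–H2O, rt
Reagents that add atoms: none
Why: Catalytic hydrogenolysis cleaves all nine aryl benzyl ethers under neutral conditions, under which the C2–O1 bonds, the interflavan bond and all five stereocentres of flavan-3-ol oligomers are normally retained.

Compound list
1 | 3,4,5-tris(benzyloxy)benzaldehyde | O=Cc1cc(OCc2ccccc2)c(OCc2ccccc2)c(OCc2ccccc2)c1 | starting material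
2 | ethyl 2-ethoxyacetate | CCOCC(=O)OCC | starting material
3 | ethyl (Z)-2-ethoxy-3-[3,4,5-tris(benzyloxy)phenyl]prop-2-enoate | CCO/C(C(=O)OCC)=C\c1cc(OCc2ccccc2)c(OCc2ccccc2)c(OCc2ccccc2)c1 | intermediate
4 | (Z)-2-ethoxy-3-[3,4,5-tris(benzyloxy)phenyl]prop-2-en-1-ol | CCO/C(CO)=C\c1cc(OCc2ccccc2)c(OCc2ccccc2)c(OCc2ccccc2)c1 | intermediate
5 | (Z)-2-ethoxy-3-[3,4,5-tris(benzyloxy)phenyl]prop-2-enal | CCO/C(C=O)=C\c1cc(OCc2ccccc2)c(OCc2ccccc2)c(OCc2ccccc2)c1 | intermediate
6 | (+)-(2R,3R)-dihydrorobinetin | Oc1ccc2c(c1)O[C@H](c1cc(O)c(O)c(O)c1)[C@@H](O)C2=O | starting material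
7 | (2R,3R)-7,3',4',5'-tetra-O-benzyldihydrorobinetin | O(Cc1ccccc1)c1ccc2c(c1)O[C@H](c1cc(OCc3ccccc3)c(OCc3ccccc3)c(OCc3ccccc3)c1)[C@@H](O)C2=O | intermediate
8 | (2R,3S,4R)-7-(benzyloxy)-2-[3,4,5-tris(benzyloxy)phenyl]chromane-3,4-diol | O(Cc1ccccc1)c1ccc2c(c1)O[C@H](c1cc(OCc3ccccc3)c(OCc3ccccc3)c(OCc3ccccc3)c1)[C@@H](O)[C@@H]2O | intermediate
9 | 3,4-di-O-acetate of 8 | O(Cc1ccccc1)c1ccc2c(c1)O[C@H](c1cc(OCc3ccccc3)c(OCc3ccccc3)c(OCc3ccccc3)c1)[C@@H](OC(C)=O)[C@@H]2OC(C)=O | intermediate
10 | phloroglucinol | Oc1cc(O)cc(O)c1 | starting material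
11 | 3-O-acetyl-tetra-O-benzylrobinetinidol-(4α→2)-phloroglucinol (2R,3S,4S) | O(Cc1ccccc1)c1ccc2c(c1)O[C@H](c1cc(OCc3ccccc3)c(OCc3ccccc3)c(OCc3ccccc3)c1)[C@@H](OC(C)=O)[C@@H]2c1c(O)cc(O)cc1O | intermediate
12 | para-O-triisopropylsilyl ether of 11 | O(Cc1ccccc1)c1ccc2c(c1)O[C@H](c1cc(OCc3ccccc3)c(OCc3ccccc3)c(OCc3ccccc3)c1)[C@@H](OC(C)=O)[C@@H]2c1c(O)cc(O[Si](C(C)C)(C(C)C)C(C)C)cc1O | intermediate
13 | ring-D di-O-benzyl ether of 12 | O(Cc1ccccc1)c1ccc2c(c1)O[C@H](c1cc(OCc3ccccc3)c(OCc3ccccc3)c(OCc3ccccc3)c1)[C@@H](OC(C)=O)[C@@H]2c1c(OCc3ccccc3)cc(O[Si](C(C)C)(C(C)C)C(C)C)cc1OCc3ccccc3 | intermediate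
14 | (2R,3S,4S)-7-(benzyloxy)-4-[2,6-bis(benzyloxy)-4-hydroxyphenyl]-2-[3,4,5-tris(benzyloxy)phenyl]chroman-3-ol | O(Cc1ccccc1)c1ccc2c(c1)O[C@H](c1cc(OCc3ccccc3)c(OCc3ccccc3)c(OCc3ccccc3)c1)[C@@H](O)[C@@H]2c1c(OCc3ccccc3)cc(O)cc1OCc3ccccc3 | intermediate
15 | 2-phenyl-4H-1,3,2-benzodioxaborin on ring D carrying the 1-ethoxy-2-arylvinyl group at C4 (C4 epimers) | O(Cc1ccccc1)c1ccc2c(c1)O[C@H](c1cc(OCc3ccccc3)c(OCc3ccccc3)c(OCc3ccccc3)c1)[C@@H](O)[C@@H]2c1c(OCc3ccccc3)cc2OB(c3ccccc3)OC(/C(OCC)=C/c3cc(OCc4ccccc4)c(OCc4ccccc4)c(OCc4ccccc4)c3)c2c1OCc3ccccc3 | intermediate (not isolated)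
16 | ring-D ortho-quinone methide (1-oxatriene O1=C8a–C4a=C4–C3=C2) | O(Cc1ccccc1)c1ccc2c(c1)O[C@H](c1cc(OCc3ccccc3)c(OCc3ccccc3)c(OCc3ccccc3)c1)[C@@H](O)[C@@H]2C1=C(OCc3ccccc3)/C(=C/C(OCC)=C/c3cc(OCc4ccccc4)c(OCc4ccccc4)c(OCc4ccccc4)c3)C(=O)C=C1OCc3ccccc3 | intermediate (not isolated)
17 | 3-ethoxy-2H-chromene dimer, C2 of ring F unassigned (both epimers) | O(Cc1ccccc1)c1ccc2c(c1)O[C@H](c1cc(OCc3ccccc3)c(OCc3ccccc3)c(OCc3ccccc3)c1)[C@@H](O)[C@@H]2c1c(OCc3ccccc3)cc2c(c1OCc3ccccc3)C=C(OCC)C(c1cc(OCc3ccccc3)c(OCc3ccccc3)c(OCc3ccccc3)c1)O2 | intermediate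
18 | flavan-3-one dimer, C2 of ring F epimeric and labile | O(Cc1ccccc1)c1ccc2c(c1)O[C@H](c1cc(OCc3ccccc3)c(OCc3ccccc3)c(OCc3ccccc3)c1)[C@@H](O)[C@@H]2c1c(OCc3ccccc3)cc2c(c1OCc3ccccc3)CC(=O)C(c1cc(OCc3ccccc3)c(OCc3ccccc3)c(OCc3ccccc3)c1)O2 | intermediate
19 | nona-O-benzyl-robinetinidol-(4α→6)-epigallocatechin | O(Cc1ccccc1)c1ccc2c(c1)O[C@H](c1cc(OCc3ccccc3)c(OCc3ccccc3)c(OCc3ccccc3)c1)[C@@H](O)[C@@H]2c1c(OCc3ccccc3)cc2c(c1OCc3ccccc3)C[C@@H](O)[C@@H](c1cc(OCc3ccccc3)c(OCc3ccccc3)c(OCc3ccccc3)c1)O2 | intermediate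
20 | robinetinidol-(4α→6)-epigallocatechin | Oc1ccc2c(c1)O[C@H](c1cc(O)c(O)c(O)c1)[C@@H](O)[C@@H]2c1c(O)cc2c(c1O)C[C@@H](O)[C@@H](c1cc(O)c(O)c(O)c1)O2 | target

Total step count: 14. Longest linear sequence: 11 steps (steps 4 to 14, from 6).

Steps most likely to fail

Step 11. Several things may go wrong. Ring D may attack the β-carbon of the enal in a conjugate sense. The enol ether may be lost to the water released. C–C bond formation at the crowded ring-D carbon may be sluggish. The quinone methide may be trapped intermolecularly before it closes. The fallback replaces electrophilic substitution by carbanion addition and sets out from 14.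
- NBS (1 equiv, CH2Cl2, −78 °C) should brominate ring D, the most electron-rich ring, at one of its two equivalent open positions to give the ring-D ortho-bromophenol F1.
- nBuLi (3.3 equiv, THF, −78 °C) deprotonates both hydroxyls and exchanges bromine for lithium, and 1,2-addition to 5 gives the ortho-hydroxyaryl allylic alcohol F2.
- Warming with pyridinium tosylate in toluene removes water by way of 16 and comes back to the route at 17.

Step 13. The catalyst may discriminate poorly between the two equilibrating C2 epimers. The sense of induction may be opposite to that inferred by analogy. The enolisable ketone may degrade under base. The fallback uses substrate control and separation and sets out from 18.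
- LiBH(sBu)3 with LiBr in THF at −78 °C delivers hydride anti to ring E in either epimer and should give only 2,3-cis carbinols.
- These are 19 and nona-O-benzyl-robinetinidol-(4α→6)-ent-epigallocatechin F3.
- The two are diastereomers and are separated by chromatography, which comes back to the route at 19.

Step 8. Silylation may spread to the hindered hydroxyls, or more than one hydroxyl may be silylated, which would blur the oxygen differentiation that fixes the 4→6 connectivity. The fallback caps carbon with halogen instead of differentiating the oxygens and sets out from 9.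
- Purchased 3,5-bis(benzyloxy)phenol is brominated at both positions ortho to its hydroxyl (NBS, 2 equiv, iPr2NH cat., CH2Cl2, 0 °C) to give 2,6-dibromo-3,5-bis(benzyloxy)phenol F4, whose only open carbon lies between the two benzyloxy groups.
- Friedel–Crafts coupling of F4 with 9 (Me3SiOTf cat., CH2Cl2, −40 °C) gives the dibromo adduct F5.
- LiAlH4 in refluxing THF removes both bromines and the acetate and comes back to the route at 14.

Further compounds
F1 | step 11 | ring-D ortho-bromophenol, (2R,3S,4S)-7-(benzyloxy)-4-[2,6-bis(benzyloxy)-3-bromo-4-hydroxyphenyl]-2-[3,4,5-tris(benzyloxy)phenyl]chroman-3-ol | O(Cc1ccccc1)c1ccc2c(c1)O[C@H](c1cc(OCc3ccccc3)c(OCc3ccccc3)c(OCc3ccccc3)c1)[C@@H](O)[C@@H]2c1c(OCc3ccccc3)cc(O)c(Br)c1OCc3ccccc3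
F2 | step 11 | ortho-hydroxyaryl allylic alcohol (carbinol epimers) | O(Cc1ccccc1)c1ccc2c(c1)O[C@H](c1cc(OCc3ccccc3)c(OCc3ccccc3)c(OCc3ccccc3)c1)[C@@H](O)[C@@H]2c1c(OCc3ccccc3)cc(O)c(C(O)/C(OCC)=C/c3cc(OCc4ccccc4)c(OCc4ccccc4)c(OCc4ccccc4)c3)c1OCc3ccccc3
F3 | step 13 | nona-O-benzyl-robinetinidol-(4α→6)-ent-epigallocatechin (lower unit 2S,3S) | O(Cc1ccccc1)c1ccc2c(c1)O[C@H](c1cc(OCc3ccccc3)c(OCc3ccccc3)c(OCc3ccccc3)c1)[C@@H](O)[C@@H]2c1c(OCc3ccccc3)cc2c(c1OCc3ccccc3)C[C@H](O)[C@H](c1cc(OCc3ccccc3)c(OCc3ccccc3)c(OCc3ccccc3)c1)O2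
F4 | step 8 | 2,6-dibromo-3,5-bis(benzyloxy)phenol | Oc1c(Br)c(OCc2ccccc2)cc(OCc2ccccc2)c1Br
F5 | step 8 | dibromo adduct, (2R,3S,4S)-7-(benzyloxy)-4-[2,6-bis(benzyloxy)-3,5-dibromo-4-hydroxyphenyl]-2-[3,4,5-tris(benzyloxy)phenyl]chroman-3-yl acetate | O(Cc1ccccc1)c1ccc2c(c1)O[C@H](c1cc(OCc3ccccc3)c(OCc3ccccc3)c(OCc3ccccc3)c1)[C@@H](OC(C)=O)[C@@H]2c1c(OCc3ccccc3)c(Br)c(O)c(Br)c1OCc3ccccc3
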